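**Retrosynthetic overview**

1. The C7 methacrylate goes on last; the C1 ketone comes from allylic oxidation of a longipin-2-ene, and the C3 methyl from the enol triflate of a 15-norlongipinan-3-one.
2. Cyclobutane (C4–C10): cationic closure of a himachalane-type C10 cation onto the C3–C4 silyl enol ether, as in himachalyl → longipinyl.
3. Seven-membered ring (C5–C6): an epoxide-derived C6 radical adds to the enone carbon C5 of a bisabolane-type cyclohexenone (the bond of bisabolyl → himachalyl) and leaves the C3–C4 enolate needed in line 2.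
4. Bisabolane: chelation-controlled Stork–Danheiser aldol of 3-ethoxycyclohex-2-en-1-one with (R)-3-hydroxy-6-methylhept-5-en-2-one (from sulcatone), then enone transposition.
5. Ring order: six-membered (bought) → seven-membered → four-membered.

Assumption: locants C1–C15 are the longipinane locants of the target (C1 ketone, C2=C3, C15 on C3, C4 and C11 bridgeheads, C6 gem-dimethyl, C7 and C9 oxygenated, C14 on C10) and are carried through every intermediate; cyclopentadienyl rings are drawn σ-bonded in SMILES.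

**Route**

Step 1
Reactants: 1 6-methylhept-5-en-2-one
Product: 3 (3R)-3-hydroxy-6-methylhept-5-en-2-one, via anilinooxy ketone 2 (not isolated)
Conditions: PhNO (slow addition), L-proline (20 mol%), 1 (3 equiv), DMSO, rt; then CuSO4·5H2O (30 mol%), MeOH, 0 °C
Reagents that add atoms: nitrosobenzene O=Nc1ccccc1
Why: Proline-catalysed α-aminoxylation (enamine catalysis) attacks the more substituted methylene α-carbon and the L-proline enamine delivers oxygen to the same face as with cyclohexanone to set the (R)-centre that becomes C9 before CuSO4-catalysed N–O cleavage frees the hydroxy ketone.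

Step 2
Reactants: 4 3-ethoxycyclohex-2-en-1-one; 3 (3R)-3-hydroxy-6-methylhept-5-en-2-one
Product: 7 (6S)-6-[(2R,3R)-2,3-dihydroxy-6-methylhept-5-en-2-yl]-3-ethoxycyclohex-2-en-1-one, via lithium dienolate 5 (not isolated), via lithium alkoxide 6 (not isolated)
Conditions: LiN(iPr)2 (2.3 equiv), 4 (2.3 equiv), THF, −78 °C; then 3 (1 equiv), −78 °C, 1 h; AcOH, −78 °C
Reagents that add atoms: none
Why: Stork–Danheiser aldol addition in which the first equivalent of the kinetic α′-dienolate 5 deprotonates the hydroxyl and the second adds to the five-membered lithium chelate 6 anti to its CH2-prenyl arm (Cram chelate control so that C10–O is syn to C9–O) through a chair transition state of the ring-locked E-enolate (anti aldol) which sets C11 as required relative to C9 while the C10 centre is only a relay that is erased in step 7.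

Step 3
Reactants: 7 (6S)-6-[(2R,3R)-2,3-dihydroxy-6-methylhept-5-en-2-yl]-3-ethoxycyclohex-2-en-1-one
Product: 9 (4R)-4-[(2R,3R)-2,3-dihydroxy-6-methylhept-5-en-2-yl]cyclohex-2-en-1-one, via allylic alcohol 8 (not isolated)
Conditions: iBu2AlH (3.5 equiv), CH2Cl2, −78 °C; then 1 M HCl, THF, 0 °C, 20 min; used at once
Reagents that add atoms: water O
Why: Stork–Danheiser enone transposition in which 1,2-hydride reduction of the vinylogous ester and acid hydrolysis of the 3-ethoxy allylic alcohol 8 with loss of water move the carbonyl to C3 and make C5 an electrophilic β-carbon next to C11 without touching a stereocentre.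

Step 4
Reactants: 9 (4R)-4-[(2R,3R)-2,3-dihydroxy-6-methylhept-5-en-2-yl]cyclohex-2-en-1-one
Product: 10 (2R,3R)-2-hydroxy-6-methyl-2-[(1R)-4-oxocyclohex-2-en-1-yl]hept-5-en-3-yl 2-methylpropanoate
Conditions: iPrCOCl (1.1 equiv), pyridine, DMAP (5 mol%), CH2Cl2, −20 → 0 °C
Reagents that add atoms: isobutyryl chloride CC(C)C(Cl)=O
Why: DMAP-catalysed acylation is chemoselective for the only secondary hydroxyl because the tertiary C10–OH is too hindered and this puts the C9 ester of the target in place early as the neighbouring group needed in step 7.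

Step 5
Reactants: 10 (2R,3R)-2-hydroxy-6-methyl-2-[(1R)-4-oxocyclohex-2-en-1-yl]hept-5-en-3-yl 2-methylpropanoate
Product: 11 (1R,2R)-1-{[(2R)-3,3-dimethyloxiran-2-yl]methyl}-2-hydroxy-2-[(1R)-4-oxocyclohex-2-en-1-yl]propyl 2-methylpropanoate
Conditions: D-fructose-derived Shi ketone (30 mol%), KHSO5 (as 2KHSO5·KHSO4·K2SO4), K2CO3, Bu4NHSO4, MeCN/CH2(OMe)2/aq. Na2B4O7 buffer (pH 10.5), 0 °C
Reagents that add atoms: potassium peroxymonosulfate [K+].[O-]S(=O)(=O)OO
Why: Shi asymmetric epoxidation with the dioxirane of the D-fructose-derived ketone reacts only at the electron-rich trisubstituted alkene and by the spiro transition state gives the (R)-epoxide at C7 as for other terminal prenyl groups so that reagent control sets the future C7–O stereocentre.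

Step 6
Reactants: 11 (1R,2R)-1-{[(2R)-3,3-dimethyloxiran-2-yl]methyl}-2-hydroxy-2-[(1R)-4-oxocyclohex-2-en-1-yl]propyl 2-methylpropanoate
Product: 13 (5S,7R,9R,10R,11R)-3,7,10-tris(tert-butyldimethylsilyloxy)-15-nor-4,10-secolongipin-3-en-9-yl 2-methylpropanoate, via titanium enolate 12 (not isolated)
Conditions: Cp2TiCl2 (2.5 equiv), Mn dust (8 equiv), THF, rt, slow addition of crude 11 (0.01 M); then 2,6-lutidine (6 equiv), TBSOTf (4 equiv), −78 → 0 °C
Reagents that add atoms: tert-butyldimethylsilyl trifluoromethanesulfonate CC(C)(C)[Si](C)(C)OS(=O)(=O)C(F)(F)F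
Why: Proposed new method: Cp2TiCl (trivalent titanium) opens the epoxide homolytically to the tertiary C6 radical with the C7–O bond untouched (Nugent–RajanBabu opening) and this radical adds 7-exo to the enone β-carbon C5 by axial attack on the face carrying the C11 side chain (cis ring fusion) after which a second Cp2TiCl reduces the α-keto radical to the C3–C4 titanium enolate that TBSOTf silylates in place together with both hydroxyls, the closest known reactions being titanocene-mediated epoxide–enone radical cyclisations to five- and six-membered rings and 7-endo epoxypolyene cyclisations, and the bond closed is the C5–C6 bond of the bisabolyl-to-himachalyl step.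

Step 7
Reactants: 13 (5S,7R,9R,10R,11R)-3,7,10-tris(tert-butyldimethylsilyloxy)-15-nor-4,10-secolongipin-3-en-9-yl 2-methylpropanoate
Product: 15 (4S,5R,7R,9R,10S,11R)-7-(tert-butyldimethylsilyloxy)-3-oxo-15-norlongipinan-9-yl 2-methylpropanoate, via acyloxonium triflate 14 (not isolated)
Conditions: TMSOTf (20 mol%), 2,6-di-tert-butyl-4-methylpyridine (30 mol%), CH2Cl2, −78 → −40 °C
Reagents that add atoms: none
Why: Proposed new method: the silyl triflate ionises the tertiary C10–OSi bond with anchimeric help of the trans C9 isobutyrate (1,3-dioxolan-2-ylium ion 14) and the C3–C4 silyl enol ether held over C10 in the cis-fused bicycle opens this ion at C10 in a 4-exo Mukaiyama-type alkylation anti to the C9 oxygen so that C4 and C10 are set with net retention at C10 (double inversion) in the sense of the himachalyl-to-longipinyl cation closure while formation of the C=O bond makes the cyclobutane closure irreversible, the closest known chemistry being the Reetz α-tert-alkylation of silyl enol ethers and epoxide-initiated cation–olefin cyclisations terminated by enol ethers.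

Step 8
Reactants: 15 (4S,5R,7R,9R,10S,11R)-7-(tert-butyldimethylsilyloxy)-3-oxo-15-norlongipinan-9-yl 2-methylpropanoate
Product: 17 (4S,5R,7R,9R,10S,11R)-7-(tert-butyldimethylsilyloxy)-3-(trifluoromethanesulfonyloxy)-15-norlongipin-2-en-9-yl 2-methylpropanoate, via potassium enolate 16 (not isolated)
Conditions: KN(SiMe3)2 (1.1 equiv), THF, −78 °C; then PhNTf2 (1.2 equiv), −78 → 0 °C
Reagents that add atoms: N-phenylbis(trifluoromethanesulfonimide) O=S(=O)(N(c1ccccc1)S(=O)(=O)C(F)(F)F)C(F)(F)F
Why: Enolate O-sulfonylation is regiospecific because only C2 can be deprotonated (C4 is a bridgehead and Bredt's rule forbids its enolate) and no stereocentre is affected.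

Step 9
Reactants: 17 (4S,5R,7R,9R,10S,11R)-7-(tert-butyldimethylsilyloxy)-3-(trifluoromethanesulfonyloxy)-15-norlongipin-2-en-9-yl 2-methylpropanoate
Product: 18 (4R,5R,7R,9R,10S,11R)-7-(tert-butyldimethylsilyloxy)longipin-2-en-9-yl 2-methylpropanoate
Conditions: MeMgBr (1.5 equiv), Fe(acac)3 (5 mol%), THF/NMP, −30 °C, 15 min
Reagents that add atoms: methylmagnesium bromide C[Mg]Br
Why: Iron-catalysed Kumada-type cross-coupling of the alkenyl triflate (Fürstner conditions) installs the C3 methyl group C15 faster than the Grignard reagent attacks the hindered isobutyrate.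

Step 10
Reactants: 18 (4R,5R,7R,9R,10S,11R)-7-(tert-butyldimethylsilyloxy)longipin-2-en-9-yl 2-methylpropanoate
Product: 19 (4R,5S,7R,9R,10R,11R)-7-(tert-butyldimethylsilyloxy)-1-oxolongipin-2-en-9-yl 2-methylpropanoate
Conditions: t-BuOOH (5 equiv, 70% aq.), Rh2(cap)4 (1 mol%, cap = caprolactamate), K2CO3, CH2Cl2, rt
Reagents that add atoms: tert-butyl hydroperoxide CC(C)(C)OO
Why: Radical allylic C–H oxidation (Doyle conditions) takes place at the only allylic methylene C1 because the bridgehead C4–H cannot give a stabilised allyl radical and it turns the α-pinene-like alkene into the enone in the way α-pinene gives verbenone.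

Step 11
Reactants: 19 (4R,5S,7R,9R,10R,11R)-7-(tert-butyldimethylsilyloxy)-1-oxolongipin-2-en-9-yl 2-methylpropanoate
Product: 20 (4R,5S,7R,9R,10R,11R)-7-hydroxy-1-oxolongipin-2-en-9-yl 2-methylpropanoate
Conditions: HF·pyridine, THF/pyridine, 0 → 40 °C
Reagents that add atoms: none
Why: Fluoride-mediated desilylation driven by Si–F bond formation frees the hindered C7 hydroxyl and leaves the enone and the isobutyrate untouched.

Step 12
Reactants: 20 (4R,5S,7R,9R,10R,11R)-7-hydroxy-1-oxolongipin-2-en-9-yl 2-methylpropanoate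
Product: 21 (4R,5S,7R,9R,10R,11R)-9-(2-methylpropanoyloxy)-1-oxolongipin-2-en-7-yl 2-methylprop-2-enoate
Conditions: methacryloyl chloride (3 equiv), Et3N (5 equiv), DMAP (0.3 equiv), CH2Cl2, 0 → 40 °C
Reagents that add atoms: methacryloyl chloride C=C(C)C(Cl)=O
Why: DMAP-catalysed acylation (nucleophilic acyl substitution at the acid chloride) esterifies the remaining C7 hydroxyl with retention at C7 and gives the target.

**Compound list**

1 | 6-methylhept-5-en-2-one (sulcatone) | CC(=O)CCC=C(C)C | starting material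
2 | (3R)-3-(anilinooxy)-6-methylhept-5-en-2-one | CC(C)=CC[C@@H](ONc1ccccc1)C(C)=O | intermediate (not isolated)
3 | (3R)-3-hydroxy-6-methylhept-5-en-2-one | CC(C)=CC[C@@H](O)C(C)=O | intermediate
4 | 3-ethoxycyclohex-2-en-1-one | CCOC1=CC(=O)CCC1 | starting material
5 | lithium 5-ethoxycyclohexa-1,5-dien-1-olate (kinetic dienolate of 4) | CCOC1=CC(O[Li])=CCC1 | intermediate (not isolated)
6 | lithium (3R)-6-methyl-2-oxohept-5-en-3-olate | CC(C)=CC[C@@H](O[Li])C(C)=O | intermediate (not isolated)
7 | (6S)-6-[(2R,3R)-2,3-dihydroxy-6-methylhept-5-en-2-yl]-3-ethoxycyclohex-2-en-1-one | CC(C)=CC[C@@H](O)[C@](C)(O)[C@@H]1CCC(OCC)=CC1=O | intermediate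
8 | (1RS,6R)-6-[(2R,3R)-2,3-dihydroxy-6-methylhept-5-en-2-yl]-3-ethoxycyclohex-2-en-1-ol (carbinol epimers) | CC(C)=CC[C@@H](O)[C@](C)(O)[C@@H]1CCC(OCC)=CC1O | intermediate (not isolated)
9 | (4R)-4-[(2R,3R)-2,3-dihydroxy-6-methylhept-5-en-2-yl]cyclohex-2-en-1-one | CC(C)=CC[C@@H](O)[C@](C)(O)[C@@H]1CCC(=O)C=C1 | intermediate
10 | (2R,3R)-2-hydroxy-6-methyl-2-[(1R)-4-oxocyclohex-2-en-1-yl]hept-5-en-3-yl 2-methylpropanoate | CC(C)=CC[C@@H](OC(=O)C(C)C)[C@](C)(O)[C@@H]1CCC(=O)C=C1 | intermediate
11 | (1R,2R)-1-{[(2R)-3,3-dimethyloxiran-2-yl]methyl}-2-hydroxy-2-[(1R)-4-oxocyclohex-2-en-1-yl]propyl 2-methylpropanoate | CC1(C)O[C@@H]1C[C@@H](OC(=O)C(C)C)[C@](C)(O)[C@@H]2CCC(=O)C=C2 | intermediate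
12 | (5S,7R,9R,10R,11R)-3,7-bis[chlorobis(cyclopentadienyl)titaniooxy]-10-hydroxy-15-nor-4,10-secolongipin-3-en-9-yl 2-methylpropanoate (cis-fused 6/7 bicycle) | Cl[Ti](C1C=CC=C1)(C1C=CC=C1)O[C@@H]1C[C@@H](OC(=O)C(C)C)[C@](C)(O)[C@@H]2CCC(O[Ti](Cl)(C3C=CC=C3)C3C=CC=C3)=C[C@@H]2C1(C)C | intermediate (not isolated)
13 | (5S,7R,9R,10R,11R)-3,7,10-tris(tert-butyldimethylsilyloxy)-15-nor-4,10-secolongipin-3-en-9-yl 2-methylpropanoate (cis-fused himachalane-type bicycle) | CC(C)(C)[Si](C)(C)O[C@@H]1C[C@@H](OC(=O)C(C)C)[C@](C)(O[Si](C)(C)C(C)(C)C)[C@@H]2CCC(O[Si](C)(C)C(C)(C)C)=C[C@@H]2C1(C)C | intermediate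
14 | 2-isopropyl-1,3-dioxolan-2-ylium ion cis-fused at C9–C10 of the 3,7-bis(tert-butyldimethylsilyloxy) bicycle (face opposite to C4), triflate salt | CC(C)(C)[Si](C)(C)O[C@@H]1C[C@H]2OC(C(C)C)=[O+][C@@]2(C)[C@@H]3CCC(O[Si](C)(C)C(C)(C)C)=C[C@@H]3C1(C)C.[O-]S(=O)(=O)C(F)(F)F | intermediate (not isolated)
15 | (4S,5R,7R,9R,10S,11R)-7-(tert-butyldimethylsilyloxy)-3-oxo-15-norlongipinan-9-yl 2-methylpropanoate | CC(C)(C)[Si](C)(C)O[C@@H]1C[C@@H](OC(=O)C(C)C)[C@@]2(C)[C@@H]3CCC(=O)[C@H]2[C@@H]3C1(C)C | intermediate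
16 | potassium C2–C3 enolate of 15 | CC(C)(C)[Si](C)(C)O[C@@H]1C[C@@H](OC(=O)C(C)C)[C@@]2(C)[C@@H]3CC=C(O[K])[C@H]2[C@@H]3C1(C)C | intermediate (not isolated)
17 | (4S,5R,7R,9R,10S,11R)-7-(tert-butyldimethylsilyloxy)-3-(trifluoromethanesulfonyloxy)-15-norlongipin-2-en-9-yl 2-methylpropanoate | CC(C)(C)[Si](C)(C)O[C@@H]1C[C@@H](OC(=O)C(C)C)[C@@]2(C)[C@@H]3CC=C(OS(=O)(=O)C(F)(F)F)[C@H]2[C@@H]3C1(C)C | intermediate
18 | (4R,5R,7R,9R,10S,11R)-7-(tert-butyldimethylsilyloxy)longipin-2-en-9-yl 2-methylpropanoate | CC(C)(C)[Si](C)(C)O[C@@H]1C[C@@H](OC(=O)C(C)C)[C@@]2(C)[C@@H]3CC=C(C)[C@H]2[C@@H]3C1(C)C | intermediate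
19 | (4R,5S,7R,9R,10R,11R)-7-(tert-butyldimethylsilyloxy)-1-oxolongipin-2-en-9-yl 2-methylpropanoate | CC(C)(C)[Si](C)(C)O[C@@H]1C[C@@H](OC(=O)C(C)C)[C@@]2(C)[C@@H]3C(=O)C=C(C)[C@H]2[C@@H]3C1(C)C | intermediate
20 | (4R,5S,7R,9R,10R,11R)-7-hydroxy-1-oxolongipin-2-en-9-yl 2-methylpropanoate | O[C@@H]1C[C@@H](OC(=O)C(C)C)[C@@]2(C)[C@@H]3C(=O)C=C(C)[C@H]2[C@@H]3C1(C)C | intermediate
21 | (4R,5S,7R,9R,10R,11R)-9-(2-methylpropanoyloxy)-1-oxolongipin-2-en-7-yl 2-methylprop-2-enoate (CNP0214356.1) | C=C(C)C(=O)O[C@@H]1C[C@@H](OC(=O)C(C)C)[C@@]2(C)[C@@H]3C(=O)C=C(C)[C@H]2[C@@H]3C1(C)C | target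

**Totals and risks**

Total step count: 12. Longest linear sequence: 12 steps (1 → 21; 4 is bought).

Most likely to fail, step 6: the 7-exo radical closure must beat reduction or elimination of the tertiary radical and Lewis-acid oxolane formation by the free C10 hydroxyl, and the titanium enolate must be silylated cleanly. The fallback makes the C6 radical from a halide instead. It sets out from 11: MgBr2·OEt2 (Et2O, −20 °C) opens the epoxide at its tertiary carbon to the bromohydrin (1R,2R)-1-[(2R)-3-bromo-2-hydroxy-3-methylbutyl]-2-hydroxy-2-[(1R)-4-oxocyclohex-2-en-1-yl]propyl 2-methylpropanoate F4. CrCl2 (divalent chromium, 4 equiv, DMF, Takai-type halide reduction) then gives the same C6 radical, conjugate addition to C5 and a chromium enolate, which TBSOTf/2,6-lutidine silylates, and the route comes back at 13.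

Most likely to fail, step 7: the C10 cation can lose a proton or the enol ether can be desilylated before the strained four-membered ring closes. The fallback ends the cation with an allylsilane (Sakurai-type termination, irreversible loss of Me3Si) and also replaces steps 8 and 9. It sets out from 13: CsF/PhNTf2 (DME) converts the silyl enol ether regiospecifically into the enol triflate (5S,7R,9R,10R,11R)-7,10-bis(tert-butyldimethylsilyloxy)-3-(trifluoromethanesulfonyloxy)-15-nor-4,10-secolongipin-3-en-9-yl 2-methylpropanoate F5. Pd(PPh3)4 with Me3SiCH2ZnCl (THF) gives the allylsilane (5S,7R,9R,10R,11R)-7,10-bis(tert-butyldimethylsilyloxy)-15-(trimethylsilyl)-4,10-secolongipin-3-en-9-yl 2-methylpropanoate F6. TMSOTf (CH2Cl2, −78 °C) then closes C4–C10 to the exocyclic alkene (4R,5R,7R,9R,10S,11R)-7-(tert-butyldimethylsilyloxy)longipin-3(15)-en-9-yl 2-methylpropanoate F7. Shifting the double bond into the ring (palladium on carbon pre-saturated with H2, as for β-pinene → α-pinene) brings the route back at 18.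

Most likely to fail, step 2: the dienolate may enolise the methyl ketone or the aldolate may revert, and the C11 selectivity rests on a chair transition state with a ketone acceptor. The fallback sets C11 by catalyst control. It sets out from 3: LiCH2CO2Et (EtOAc and LiN(iPr)2, 2.2 equiv, −78 °C, same chelate control) adds to the ketone and the adduct lactonises to (4R,5R)-4-hydroxy-4-methyl-5-(3-methylbut-2-en-1-yl)oxolan-2-one F1. iBu2AlH (−78 °C) gives the lactol (4R,5R)-4-methyl-5-(3-methylbut-2-en-1-yl)oxolane-2,4-diol F2. Enamine-catalysed Michael addition of this masked aldehyde to methyl vinyl ketone, with the enantiomer of diphenylprolinol trimethylsilyl ether matched to C11, gives 4-[(3S,4R,5R)-2,4-dihydroxy-4-methyl-5-(3-methylbut-2-en-1-yl)oxolan-3-yl]butan-2-one F3. Aldol condensation (KOH, MeOH) closes the cyclohexenone and the route comes back at 9.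

Further compounds
F1 | step 2 | (4R,5R)-4-hydroxy-4-methyl-5-(3-methylbut-2-en-1-yl)oxolan-2-one | CC(C)=CC[C@H]1OC(=O)C[C@@]1(C)O
F2 | step 2 | (4R,5R)-4-methyl-5-(3-methylbut-2-en-1-yl)oxolane-2,4-diol | CC(C)=CC[C@H]1OC(O)C[C@@]1(C)O
F3 | step 2 | 4-[(3S,4R,5R)-2,4-dihydroxy-4-methyl-5-(3-methylbut-2-en-1-yl)oxolan-3-yl]butan-2-one | CC(C)=CC[C@H]1OC(O)[C@@H](CCC(C)=O)[C@@]1(C)O
F4 | step 6 | (1R,2R)-1-[(2R)-3-bromo-2-hydroxy-3-methylbutyl]-2-hydroxy-2-[(1R)-4-oxocyclohex-2-en-1-yl]propyl 2-methylpropanoate | CC(C)(Br)[C@H](O)C[C@@H](OC(=O)C(C)C)[C@](C)(O)[C@@H]1CCC(=O)C=C1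
F5 | step 7 | (5S,7R,9R,10R,11R)-7,10-bis(tert-butyldimethylsilyloxy)-3-(trifluoromethanesulfonyloxy)-15-nor-4,10-secolongipin-3-en-9-yl 2-methylpropanoate | CC(C)(C)[Si](C)(C)O[C@@H]1C[C@@H](OC(=O)C(C)C)[C@](C)(O[Si](C)(C)C(C)(C)C)[C@@H]2CCC(OS(=O)(=O)C(F)(F)F)=C[C@@H]2C1(C)C
F6 | step 7 | (5S,7R,9R,10R,11R)-7,10-bis(tert-butyldimethylsilyloxy)-15-(trimethylsilyl)-4,10-secolongipin-3-en-9-yl 2-methylpropanoate | CC(C)(C)[Si](C)(C)O[C@@H]1C[C@@H](OC(=O)C(C)C)[C@](C)(O[Si](C)(C)C(C)(C)C)[C@@H]2CCC(C[Si](C)(C)C)=C[C@@H]2C1(C)C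
F7 | step 7 | (4R,5R,7R,9R,10S,11R)-7-(tert-butyldimethylsilyloxy)longipin-3(15)-en-9-yl 2-methylpropanoate | CC(C)(C)[Si](C)(C)O[C@@H]1C[C@@H](OC(=O)C(C)C)[C@@]2(C)[C@@H]3CCC(=C)[C@H]2[C@@H]3C1(C)C
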